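**Retrosynthetic overview**

- Target 23 is epicatechin 3-O-gallate-(4β→8)-epigallocatechin 3-O-gallate-(4β→8)-catechin 3-O-gallate. The last disconnections are 22 benzyl ethers and the three gallate esters.
- Key disconnection: ring C of the upper unit is cut at C4–C4a and O1–C2, giving free phloroglucinol and epoxy carbinol 15 on C8 of the middle unit. This rests on ring A of the upper unit (C4a, C5, C6, C7, C8, C8a): besides its 5- and 7-hydroxyls it carries only the C4a–C4 bond and the O1–C2 bond, so it maps onto threefold-symmetric phloroglucinol with no regiochemical choice.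
- 15 is cut at the C8(middle)–C4(upper) bond into the aryllithium from bromo dimer 8 and cis-epoxy aldehyde 13. Aldehyde 13 carries C2, C3 and ring B of the upper unit and comes from 3,4-bis(benzyloxy)benzaldehyde by Z-olefination and Sharpless epoxidation.
- 8 is cut at the C4(middle)–C8(lower) interflavan bond into the 8-bromo-4-alkoxy epigallocatechin electrophile 6 and tetra-O-benzylcatechin 2. The C8 bromide is placed on the monomer, where bromination of ring A is reliable.
- Ring order: all rings of the lower and middle units come intact from (+)-catechin and (−)-epigallocatechin, ring B of the upper unit from the benzaldehyde and ring A from phloroglucinol. Ring C of the upper unit is the only ring formed, in step 12.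

Key step: step 12

Remark: halogen–lithium exchange in step 11 would not tolerate aryl esters, so the two C3 hydroxyls of the dimer are carried as TBS ethers through steps 11 and 12 and all three gallates are attached together in step 15; (−)-epigallocatechin, 3,4-bis(benzyloxy)benzaldehyde and 3,4,5-tris(benzyloxy)benzoic acid are assumed to be purchased.

**Route**

Step 1
Reactants: 1 (+)-catechin
Product: 2 5,7,3',4'-tetra-O-benzyl-(+)-catechin
Conditions: BnBr (4.4 equiv), K2CO3, DMF, Ar, 0 °C to rt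
Reagents that add atoms: benzyl bromide, BrCc1ccccc1
Why: Williamson etherification in which K2CO3 deprotonates only the four phenols, so the secondary C3 hydroxyl stays free and the C2 and C3 stereocentres of catechin are carried over unchanged.

Step 2
Reactants: 3 (−)-epigallocatechin
Product: 4 5,7,3',4',5'-penta-O-benzyl-(−)-epigallocatechin
Conditions: BnBr (5.5 equiv), K2CO3, degassed DMF, Ar, 0 °C to rt
Reagents that add atoms: benzyl bromide, BrCc1ccccc1
Why: The same Williamson etherification on the five phenols, run cold and without oxygen because the pyrogallol ring B is oxidation-prone and a free-phenol flavan can epimerise at C2 in warm base; C2 and C3 are carried over.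

Step 3
Reactants: 4 5,7,3',4',5'-penta-O-benzyl-(−)-epigallocatechin
Product: 5 (2R,3R,4S)-5,7,3',4',5'-penta-O-benzyl-4-(2-ethoxyethoxy)epigallocatechin
Conditions: DDQ (2 equiv), 2-ethoxyethanol (5 equiv), CH2Cl2, rt
Reagents that add atoms: 2-ethoxyethanol, CCOCCO
Why: DDQ oxidation of the benzylic C4–H gives a flavan-4-yl cation stabilised by the 5,7-dibenzyloxy ring A, which the alcohol should trap trans to the C3 hydroxyl (the usual C4 activation of benzylated flavan-3-ols); the C4 configuration does not matter because this centre is ionised again in step 5.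

Step 4
Reactants: 5 (2R,3R,4S)-5,7,3',4',5'-penta-O-benzyl-4-(2-ethoxyethoxy)epigallocatechin
Product: 6 8-bromo derivative of 5
Conditions: NBS (1.05 equiv), CH2Cl2, −78 °C to 0 °C
Reagents that add atoms: N-bromosuccinimide, O=C1CCC(=O)N1Br
Why: Electrophilic aromatic bromination, expected at C8 of ring A as in other 5,7-di-O-benzyl flavans; the bromide caps the electrophile against self-condensation in step 5 and is the metalation handle for step 11.

Step 5
Reactants: 6 8-bromo-4-(2-ethoxyethoxy) electrophile; 2 5,7,3',4'-tetra-O-benzyl-(+)-catechin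
Product: 7 8-bromo-penta-O-benzylepigallocatechin-(4β→8)-tetra-O-benzylcatechin (both 3-OH free)
Conditions: 2 (3 equiv), TMSOTf (0.5 equiv), CH2Cl2, −78 to −40 °C
Reagents that add atoms: none
Why: Lewis-acid-promoted Friedel–Crafts coupling of a flavan-4-yl cation with C8 of a benzylated flavan-3-ol, in which ring A of 2 should add from the face opposite the cis-disposed C2 aryl and C3 oxygen of the cation and so set C4 of the middle unit as the 3,4-trans (4β) isomer.

Step 6
Reactants: 7 bromo dimer diol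
Product: 8 bromo dimer bis-TBS ether (TBS on O3 of both units)
Conditions: TBSOTf (3 equiv), 2,6-lutidine (5 equiv), CH2Cl2, 0 °C to rt
Reagents that add atoms: tert-butyldimethylsilyl triflate, CC(C)(C)[Si](C)(C)OS(=O)(=O)C(F)(F)F
Why: Silylation with a silyl triflate and a hindered base reaches even the crowded C3 hydroxyl next to the interflavan bond and masks both alcohols as ethers that tolerate t-BuLi and hexafluoroisopropanol.

Step 7
Reactants: 9 3,4-bis(benzyloxy)benzaldehyde
Product: 10 methyl (Z)-3-[3,4-bis(benzyloxy)phenyl]prop-2-enoate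
Conditions: (CF3CH2O)2P(O)CH2CO2Me, KN(SiMe3)2, 18-crown-6, THF, −78 °C
Reagents that add atoms: methyl bis(2,2,2-trifluoroethyl)phosphonoacetate, COC(=O)CP(=O)(OCC(F)(F)F)OCC(F)(F)F
Why: Still–Gennari variant of the Horner–Wadsworth–Emmons olefination, in which the trifluoroethyl phosphonate makes elimination from the first adduct fast and should therefore give the Z-enoate from an aromatic aldehyde.

Step 8
Reactants: 10 methyl (Z)-3-[3,4-bis(benzyloxy)phenyl]prop-2-enoate
Product: 11 (Z)-3-[3,4-bis(benzyloxy)phenyl]prop-2-en-1-ol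
Conditions: i-Bu2AlH (2.5 equiv), CH2Cl2, −78 °C
Reagents that add atoms: none
Why: 1,2-Reduction of the conjugated ester by the aluminium hydride at low temperature gives the allylic alcohol without isomerising the Z double bond.

Step 9
Reactants: 11 (Z)-3-[3,4-bis(benzyloxy)phenyl]prop-2-en-1-ol
Product: 12 [(2R,3S)-3-[3,4-bis(benzyloxy)phenyl]oxiran-2-yl]methanol (cis)
Conditions: Ti(OiPr)4 (20 mol%), D-(−)-diethyl tartrate (24 mol%), t-BuOOH, 4 Å molecular sieves, CH2Cl2, −20 °C
Reagents that add atoms: tert-butyl hydroperoxide, CC(C)(C)OO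
Why: Sharpless asymmetric epoxidation of a Z-allylic alcohol, in which the titanium complex of D-(−)-diethyl tartrate should deliver oxygen to the face giving the (2R,3S) epoxy alcohol, the cis relationship coming from the alkene geometry and the absolute configuration of both new centres from the tartrate.

Step 10
Reactants: 12 cis-epoxy alcohol
Product: 13 (2S,3S)-3-[3,4-bis(benzyloxy)phenyl]oxirane-2-carbaldehyde (cis)
Conditions: Dess–Martin periodinane, NaHCO3, CH2Cl2, 0 °C; used at once
Reagents that add atoms: none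
Why: Dess–Martin oxidation under bicarbonate buffering converts the primary alcohol into the aldehyde under near-neutral conditions that should spare the acid-labile aryl epoxide and not epimerise the oxirane carbon.

Step 11
Reactants: 8 bromo dimer bis-TBS ether; 13 cis-epoxy aldehyde
Product: 15 C8 epoxy carbinol of the dimer bis-TBS ether (either carbinol epimer), via 8-lithio dimer bis-TBS ether 14 (not isolated)
Conditions: t-BuLi (2.1 equiv), THF, −78 °C; then 13 (1.3 equiv), −78 °C; pH 7 phosphate buffer; crude product used at once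
Reagents that add atoms: none
Why: Bromine–lithium exchange is faster at −78 °C than attack on benzyl or silyl ethers, and the aryllithium then adds to the aldehyde carbonyl in preference to the epoxide (1,2-addition of an aryllithium to an α,β-epoxy aldehyde); the new carbinol centre need not be controlled because it is ionised in step 12.

Step 12
Reactants: 15 C8 epoxy carbinol of the dimer bis-TBS ether; 16 phloroglucinol
Product: 18 trimer bis-TBS ether bearing free 3-OH/5-OH/7-OH on the new upper unit, via C4-phloroglucinyl cis-epoxide 17 (not isolated)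
Conditions: 16 (10 equiv), (CF3)2CHOH/CH2Cl2 (4:1), −20 to 0 °C
Reagents that add atoms: none
Why: Proposed new method: in hexafluoroisopropanol the carbinol of 15, which sits on a ring carrying oxygen at both ortho positions and at the para position, should ionise to a quinone-methide-like benzylic cation that excess phloroglucinol captures through carbon (Friedel–Crafts alkylation, C4–C4a) to give 17, after which one of its two equivalent ortho hydroxyls opens the hydrogen-bond-activated epoxide at the benzylic carbon (O1–C2). The closest known reaction types are the capture of flavan-4-yl cations by phloroglucinol, catalyst-free Friedel–Crafts alkylation with electron-rich benzylic alcohols in hexafluoroisopropanol, acid-promoted 6-endo epoxide–phenol cyclisations that give flavan-3-ols, and anti-selective nucleophilic additions to cis-α,β-epoxy aldehydes; the tandem use of a free triphenol as a three-atom partner for an epoxy carbinol has not been shown. Ring C of the upper unit closes in a 6-endo-tet mode, preferred over 5-exo attack at C3 because only C2 is benzylic to the electron-rich 3,4-dibenzyloxyphenyl group. C4 should be controlled by the epoxide stereocentre at C3, since the cation is expected to hold the C3–H bond in its plane facing the ortho-disubstituted ring (allylic 1,3-strain) and the arene to add anti to the solvated epoxide C3–O bond, which gives the 3,4-trans (4β) arrangement; C2 is set by SN2-type inversion of the cis-epoxide carbon, which gives the 2,3-cis relationship, and C3 keeps its C–O bond. The step needs ionisation of the carbinol before the epoxide, which the trioxygenated benzylic position and the low temperature should secure, and monoalkylation of the arene, which the large excess of phloroglucinol should secure; it needs no regiochemical choice, because every carbon and every hydroxyl of phloroglucinol is equivalent.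

Step 13
Reactants: 18 trimer bis-TBS ether with free 3-OH/5-OH/7-OH on the upper unit
Product: 19 trimer bis-TBS ether with 5,7-di-O-benzyl upper unit and free upper 3-OH
Conditions: BnBr (2.4 equiv), K2CO3, DMF, rt
Reagents that add atoms: benzyl bromide, BrCc1ccccc1
Why: Williamson etherification with a weak base alkylates only the two phenols of the new ring A and leaves the secondary C3 hydroxyl of the upper unit free for acylation.

Step 14
Reactants: 19 trimer bis-TBS ether with free upper 3-OH
Product: 20 perbenzylated trimer triol (3-OH free on all three units)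
Conditions: Bu4NF, THF, rt to 45 °C
Reagents that add atoms: none
Why: Fluoride-induced cleavage of the two silyl ethers frees the C3 hydroxyls of the middle and lower units without affecting benzyl ethers or interflavan bonds.

Step 15
Reactants: 20 perbenzylated trimer triol; 21 3,4,5-tris(benzyloxy)benzoic acid
Product: 22 perbenzylated trimer tris(3-O-gallate)
Conditions: 21 (4.5 equiv), DCC (5 equiv), DMAP (1.5 equiv), CH2Cl2, rt to 40 °C
Reagents that add atoms: 3,4,5-tris(benzyloxy)benzoic acid (compound 21; one molecule is taken up by each C3 hydroxyl, three in all), OC(=O)c1cc(OCc2ccccc2)c(OCc2ccccc2)c(OCc2ccccc2)c1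
Why: Steglich esterification (carbodiimide activation with DMAP as acyl-transfer catalyst) should acylate each of the three secondary C3 hydroxyls of 20 with one molecule of 21, the water of each condensation ending up in the urea; this is the usual way to 3-O-galloylate benzylated flavan-3-ols and their 4-aryl oligomers, and it touches no stereocentre.

Step 16
Reactants: 22 perbenzylated trimer tris(3-O-gallate)
Product: 23 epicatechin 3-O-gallate-(4β→8)-epigallocatechin 3-O-gallate-(4β→8)-catechin 3-O-gallate (CNP0321910.1)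
Conditions: H2 (1 atm), Pd(OH)2/C, THF/MeOH/H2O, rt
Reagents that add atoms: none
Why: Catalytic hydrogenolysis cleaves all 22 benzyl ethers, while the gallate esters, the interflavan bonds and the C2–O1 bonds of the flavan rings are expected to stay intact under these standard final-deprotection conditions for galloylated proanthocyanidins.

**Compound list**

1 | (+)-catechin | Oc1cc(O)c2c(c1)O[C@H](c1ccc(O)c(O)c1)[C@@H](O)C2 | starting material
2 | 5,7,3',4'-tetra-O-benzyl-(+)-catechin (2R,3S) | O[C@H]1Cc2c(OCc5ccccc5)cc(OCc5ccccc5)cc2O[C@@H]1c1ccc(OCc5ccccc5)c(OCc5ccccc5)c1 | intermediate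
3 | (−)-epigallocatechin (2R,3R) | O[C@@H]1Cc2c(O)cc(O)cc2O[C@@H]1c1cc(O)c(O)c(O)c1 | starting material
4 | 5,7,3',4',5'-penta-O-benzyl-(−)-epigallocatechin | O[C@@H]1Cc2c(OCc5ccccc5)cc(OCc5ccccc5)cc2O[C@@H]1c1cc(OCc5ccccc5)c(OCc5ccccc5)c(OCc5ccccc5)c1 | intermediate
5 | (2R,3R,4S)-5,7,3',4',5'-penta-O-benzyl-4-(2-ethoxyethoxy)epigallocatechin (4β ether, trans to 3-OH) | O[C@@H]1[C@@H](OCCOCC)c2c(OCc5ccccc5)cc(OCc5ccccc5)cc2O[C@@H]1c1cc(OCc5ccccc5)c(OCc5ccccc5)c(OCc5ccccc5)c1 | intermediate
6 | 8-bromo derivative of 5 | O[C@@H]1[C@@H](OCCOCC)c2c(OCc5ccccc5)cc(OCc5ccccc5)c(Br)c2O[C@@H]1c1cc(OCc5ccccc5)c(OCc5ccccc5)c(OCc5ccccc5)c1 | intermediate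
7 | 8-bromo-penta-O-benzylepigallocatechin-(4β→8)-tetra-O-benzylcatechin, both 3-OH free | O[C@@H]1[C@@H](c2c(OCc5ccccc5)cc(OCc5ccccc5)c3c2O[C@H](c2ccc(OCc5ccccc5)c(OCc5ccccc5)c2)[C@@H](O)C3)c2c(OCc5ccccc5)cc(OCc5ccccc5)c(Br)c2O[C@@H]1c1cc(OCc5ccccc5)c(OCc5ccccc5)c(OCc5ccccc5)c1 | intermediate
8 | bis-TBS ether of 7 (TBS on O3 of both units) | CC(C)(C)[Si](C)(C)O[C@@H]1[C@@H](c2c(OCc5ccccc5)cc(OCc5ccccc5)c3c2O[C@H](c2ccc(OCc5ccccc5)c(OCc5ccccc5)c2)[C@@H](O[Si](C)(C)C(C)(C)C)C3)c2c(OCc5ccccc5)cc(OCc5ccccc5)c(Br)c2O[C@@H]1c1cc(OCc5ccccc5)c(OCc5ccccc5)c(OCc5ccccc5)c1 | intermediate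
9 | 3,4-bis(benzyloxy)benzaldehyde | O=Cc1ccc(OCc2ccccc2)c(OCc2ccccc2)c1 | starting material
10 | methyl (Z)-3-[3,4-bis(benzyloxy)phenyl]prop-2-enoate | COC(=O)/C=C\c1ccc(OCc2ccccc2)c(OCc2ccccc2)c1 | intermediate
11 | (Z)-3-[3,4-bis(benzyloxy)phenyl]prop-2-en-1-ol | OC/C=C\c1ccc(OCc2ccccc2)c(OCc2ccccc2)c1 | intermediate
12 | [(2R,3S)-3-[3,4-bis(benzyloxy)phenyl]oxiran-2-yl]methanol (cis) | OC[C@H]1O[C@H]1c1ccc(OCc2ccccc2)c(OCc2ccccc2)c1 | intermediate
13 | (2S,3S)-3-[3,4-bis(benzyloxy)phenyl]oxirane-2-carbaldehyde (cis) | O=C[C@H]1O[C@H]1c1ccc(OCc2ccccc2)c(OCc2ccccc2)c1 | intermediate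
14 | 8-lithio dimer bis-TBS ether (8 with Li in place of Br) | CC(C)(C)[Si](C)(C)O[C@@H]1[C@@H](c2c(OCc5ccccc5)cc(OCc5ccccc5)c3c2O[C@H](c2ccc(OCc5ccccc5)c(OCc5ccccc5)c2)[C@@H](O[Si](C)(C)C(C)(C)C)C3)c2c(OCc5ccccc5)cc(OCc5ccccc5)c([Li])c2O[C@@H]1c1cc(OCc5ccccc5)c(OCc5ccccc5)c(OCc5ccccc5)c1 | intermediate (not isolated)
15 | dimer bis-TBS ether bearing at C8 of the epigallocatechin unit the group CH(OH)[(2R,3S)-3-(3,4-dibenzyloxyphenyl)oxiran-2-yl] (cis-epoxide, carbinol as either epimer) | CC(C)(C)[Si](C)(C)O[C@@H]1[C@@H](c2c(OCc5ccccc5)cc(OCc5ccccc5)c3c2O[C@H](c2ccc(OCc5ccccc5)c(OCc5ccccc5)c2)[C@@H](O[Si](C)(C)C(C)(C)C)C3)c2c(OCc5ccccc5)cc(OCc5ccccc5)c(C(O)[C@H]4O[C@H]4c4ccc(OCc5ccccc5)c(OCc5ccccc5)c4)c2O[C@@H]1c1cc(OCc5ccccc5)c(OCc5ccccc5)c(OCc5ccccc5)c1 | intermediate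
16 | phloroglucinol | Oc1cc(O)cc(O)c1 | starting material
17 | Friedel–Crafts adduct: 15 with the carbinol OH replaced by a 2,4,6-trihydroxyphenyl group (new centre configured as C4 of 18), cis-epoxide intact | CC(C)(C)[Si](C)(C)O[C@@H]1[C@@H](c2c(OCc5ccccc5)cc(OCc5ccccc5)c3c2O[C@H](c2ccc(OCc5ccccc5)c(OCc5ccccc5)c2)[C@@H](O[Si](C)(C)C(C)(C)C)C3)c2c(OCc5ccccc5)cc(OCc5ccccc5)c([C@@H](c3c(O)cc(O)cc3O)[C@H]4O[C@H]4c4ccc(OCc5ccccc5)c(OCc5ccccc5)c4)c2O[C@@H]1c1cc(OCc5ccccc5)c(OCc5ccccc5)c(OCc5ccccc5)c1 | intermediate (not isolated)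
18 | trimer: upper unit 3',4'-di-O-benzylepicatechin (2R,3R,4R) with free 3-, 5- and 7-OH, linked 4β→8 to the middle unit; middle and lower units protected as in 8 | CC(C)(C)[Si](C)(C)O[C@@H]1[C@@H](c2c(OCc5ccccc5)cc(OCc5ccccc5)c3c2O[C@H](c2ccc(OCc5ccccc5)c(OCc5ccccc5)c2)[C@@H](O[Si](C)(C)C(C)(C)C)C3)c2c(OCc5ccccc5)cc(OCc5ccccc5)c([C@H]3c4c(O)cc(O)cc4O[C@H](c4ccc(OCc5ccccc5)c(OCc5ccccc5)c4)[C@@H]3O)c2O[C@@H]1c1cc(OCc5ccccc5)c(OCc5ccccc5)c(OCc5ccccc5)c1 | intermediate
19 | 5,7-di-O-benzyl ether of 18 (upper 3-OH free, TBS on O3 of middle and lower units) | CC(C)(C)[Si](C)(C)O[C@@H]1[C@@H](c2c(OCc5ccccc5)cc(OCc5ccccc5)c3c2O[C@H](c2ccc(OCc5ccccc5)c(OCc5ccccc5)c2)[C@@H](O[Si](C)(C)C(C)(C)C)C3)c2c(OCc5ccccc5)cc(OCc5ccccc5)c([C@H]3c4c(OCc5ccccc5)cc(OCc5ccccc5)cc4O[C@H](c4ccc(OCc5ccccc5)c(OCc5ccccc5)c4)[C@@H]3O)c2O[C@@H]1c1cc(OCc5ccccc5)c(OCc5ccccc5)c(OCc5ccccc5)c1 | intermediate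
20 | perbenzylated epicatechin-(4β→8)-epigallocatechin-(4β→8)-catechin with all three 3-OH free | O[C@@H]1[C@@H](c2c(OCc5ccccc5)cc(OCc5ccccc5)c3c2O[C@H](c2ccc(OCc5ccccc5)c(OCc5ccccc5)c2)[C@@H](O)C3)c2c(OCc5ccccc5)cc(OCc5ccccc5)c([C@H]3c4c(OCc5ccccc5)cc(OCc5ccccc5)cc4O[C@H](c4ccc(OCc5ccccc5)c(OCc5ccccc5)c4)[C@@H]3O)c2O[C@@H]1c1cc(OCc5ccccc5)c(OCc5ccccc5)c(OCc5ccccc5)c1 | intermediate
21 | 3,4,5-tris(benzyloxy)benzoic acid | OC(=O)c1cc(OCc2ccccc2)c(OCc2ccccc2)c(OCc2ccccc2)c1 | starting material
22 | perbenzylated trimer tris[3-O-(3,4,5-tribenzyloxybenzoate)] (22 benzyl ethers) | O=C(O[C@@H]1[C@@H](c2c(OCc5ccccc5)cc(OCc5ccccc5)c3c2O[C@H](c2ccc(OCc5ccccc5)c(OCc5ccccc5)c2)[C@@H](OC(=O)c2cc(OCc5ccccc5)c(OCc5ccccc5)c(OCc5ccccc5)c2)C3)c2c(OCc5ccccc5)cc(OCc5ccccc5)c([C@H]3c4c(OCc5ccccc5)cc(OCc5ccccc5)cc4O[C@H](c4ccc(OCc5ccccc5)c(OCc5ccccc5)c4)[C@@H]3OC(=O)c3cc(OCc5ccccc5)c(OCc5ccccc5)c(OCc5ccccc5)c3)c2O[C@@H]1c1cc(OCc5ccccc5)c(OCc5ccccc5)c(OCc5ccccc5)c1)c1cc(OCc5ccccc5)c(OCc5ccccc5)c(OCc5ccccc5)c1 | intermediate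
23 | epicatechin 3-O-gallate-(4β→8)-epigallocatechin 3-O-gallate-(4β→8)-catechin 3-O-gallate (CNP0321910.1) | O=C(O[C@@H]1[C@@H](c2c(O)cc(O)c3c2O[C@H](c2ccc(O)c(O)c2)[C@@H](OC(=O)c2cc(O)c(O)c(O)c2)C3)c2c(O)cc(O)c([C@H]3c4c(O)cc(O)cc4O[C@H](c4ccc(O)c(O)c4)[C@@H]3OC(=O)c3cc(O)c(O)c(O)c3)c2O[C@@H]1c1cc(O)c(O)c(O)c1)c1cc(O)c(O)c(O)c1 | target

**Step count and risks**

Total step count: 16.
Longest linear sequence: 11 steps (steps 2 to 6, then 11 to 16, from (−)-epigallocatechin).

Steps most likely to fail: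

1. Step 12 (proposed new method). The arene may add to the cation with poor or reversed facial selectivity, because C2 of the epoxide and its cis aryl group lie on the face that must be attacked. The epoxide may also open through a free benzylic cation, losing the inversion at C2, and the electron-rich product may be alkylated a second time. The fallback uses the known Lewis-acid coupling of flavan-4-yl cations and sets out from 8. Bromine–lithium exchange with n-BuLi in THF at −78 °C followed by a methanol quench would give the debrominated dimer bis-TBS ether F1. In parallel, purchased (−)-epicatechin would be benzylated (BnBr, K2CO3, DMF) to 5,7,3',4'-tetra-O-benzyl-(−)-epicatechin F2 and then oxidised with DDQ in the presence of 2-ethoxyethanol to its 4β-(2-ethoxyethoxy) derivative F3. TMSOTf-promoted coupling of F3 with F1 in CH2Cl2 at −78 °C should occur at C8 of the upper unit of the benzylated dimer and trans to the C3 oxygen of the 2,3-cis cation. This would give 19 directly, where the fallback rejoins the route before step 14.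

2. Step 11. The hindered aryllithium may be protonated or may destroy the base-sensitive epoxy aldehyde instead of adding to it, and the very electron-rich carbinol may ionise during work-up. The fallback sets out from 8 and builds the side chain stepwise, with the epoxide made last. Exchange with t-BuLi and a DMF quench would give the dimer 8-carbaldehyde bis-TBS ether F4. Aldehyde 9 would be converted with dimethyl (1-diazo-2-oxopropyl)phosphonate and K2CO3 in methanol (Ohira–Bestmann) into 4-ethynyl-1,2-bis(benzyloxy)benzene F5. The lithium acetylide of F5 (n-BuLi, THF, −78 °C) would add to F4 to give the propargylic alcohol F6. Semihydrogenation over Pd/CaCO3 poisoned with Pb(OAc)2 and quinoline (Lindlar catalyst) would give the Z-allylic alcohol F7. Asymmetric epoxidation of F7 with KHSO5 and a Shi-type oxazolidinone-bearing chiral ketone for cis-alkenes, in the enantiomeric series that matches the epoxide of 15, would then give 15, where the fallback rejoins the route before step 12.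

3. Step 9. Epoxidation of a Z-allylic alcohol is slow, so the electron-rich benzylic epoxide may be opened by the titanium alkoxide medium before it is isolated, and enantiofacial control may be incomplete. The fallback sets out from 10 and makes the epoxide on the ester, where the electron-withdrawing group stabilises it. Jacobsen epoxidation of 10 with the (S,S)-N,N'-bis(3,5-di-tert-butylsalicylidene)-1,2-cyclohexanediamine MnCl complex (trivalent manganese), NaOCl and 4-phenylpyridine N-oxide in CH2Cl2 would give methyl (2S,3S)-3-[3,4-bis(benzyloxy)phenyl]oxirane-2-carboxylate F8. Partial reduction of F8 with i-Bu2AlH (1 equiv) in toluene at −78 °C would give 13, where the fallback rejoins the route before step 11.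

**Further compounds**

F1 | step 12 | debrominated dimer bis-TBS ether (8 with H at C8) | CC(C)(C)[Si](C)(C)O[C@@H]1[C@@H](c2c(OCc5ccccc5)cc(OCc5ccccc5)c3c2O[C@H](c2ccc(OCc5ccccc5)c(OCc5ccccc5)c2)[C@@H](O[Si](C)(C)C(C)(C)C)C3)c2c(OCc5ccccc5)cc(OCc5ccccc5)cc2O[C@@H]1c1cc(OCc5ccccc5)c(OCc5ccccc5)c(OCc5ccccc5)c1
F2 | step 12 | 5,7,3',4'-tetra-O-benzyl-(−)-epicatechin | O[C@@H]1Cc2c(OCc5ccccc5)cc(OCc5ccccc5)cc2O[C@@H]1c1ccc(OCc5ccccc5)c(OCc5ccccc5)c1
F3 | step 12 | (2R,3R,4S)-5,7,3',4'-tetra-O-benzyl-4-(2-ethoxyethoxy)epicatechin | O[C@@H]1[C@@H](OCCOCC)c2c(OCc5ccccc5)cc(OCc5ccccc5)cc2O[C@@H]1c1ccc(OCc5ccccc5)c(OCc5ccccc5)c1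
F4 | step 11 | dimer 8-carbaldehyde bis-TBS ether | CC(C)(C)[Si](C)(C)O[C@@H]1[C@@H](c2c(OCc5ccccc5)cc(OCc5ccccc5)c3c2O[C@H](c2ccc(OCc5ccccc5)c(OCc5ccccc5)c2)[C@@H](O[Si](C)(C)C(C)(C)C)C3)c2c(OCc5ccccc5)cc(OCc5ccccc5)c(C=O)c2O[C@@H]1c1cc(OCc5ccccc5)c(OCc5ccccc5)c(OCc5ccccc5)c1
F5 | step 11 | 4-ethynyl-1,2-bis(benzyloxy)benzene | C#Cc1ccc(OCc2ccccc2)c(OCc2ccccc2)c1
F6 | step 11 | C8 propargylic alcohol of the dimer bis-TBS ether (carbinol as either epimer) | CC(C)(C)[Si](C)(C)O[C@@H]1[C@@H](c2c(OCc5ccccc5)cc(OCc5ccccc5)c3c2O[C@H](c2ccc(OCc5ccccc5)c(OCc5ccccc5)c2)[C@@H](O[Si](C)(C)C(C)(C)C)C3)c2c(OCc5ccccc5)cc(OCc5ccccc5)c(C(O)C#Cc4ccc(OCc5ccccc5)c(OCc5ccccc5)c4)c2O[C@@H]1c1cc(OCc5ccccc5)c(OCc5ccccc5)c(OCc5ccccc5)c1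
F7 | step 11 | C8 (Z)-allylic alcohol of the dimer bis-TBS ether (carbinol as either epimer) | CC(C)(C)[Si](C)(C)O[C@@H]1[C@@H](c2c(OCc5ccccc5)cc(OCc5ccccc5)c3c2O[C@H](c2ccc(OCc5ccccc5)c(OCc5ccccc5)c2)[C@@H](O[Si](C)(C)C(C)(C)C)C3)c2c(OCc5ccccc5)cc(OCc5ccccc5)c(C(O)/C=C\c4ccc(OCc5ccccc5)c(OCc5ccccc5)c4)c2O[C@@H]1c1cc(OCc5ccccc5)c(OCc5ccccc5)c(OCc5ccccc5)c1
F8 | step 9 | methyl (2S,3S)-3-[3,4-bis(benzyloxy)phenyl]oxirane-2-carboxylate (cis) | COC(=O)[C@H]1O[C@H]1c1ccc(OCc2ccccc2)c(OCc2ccccc2)c1
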